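**Retrosynthetic overview**
1. Feature: ring A (azepine N4–C5–C6–C7–C8–C9=C9a, tuberostemonine numbering) meets the rest of the pentacycle only at N4 and at the enamine carbons C9/C9a. Its CH2 chain C5–C8 is cut in the middle (C6/C7) into an N4-acryloyl arm and a C9-allyl arm. Ring-closing metathesis rejoins them. C6=C7 saturation, C5 lactam-to-amine reduction and O-desilylation then finish the target.
2. Ring B: the N-acryloyl enamide comes from acylation of the C9a=N4 1-pyrroline, made by cyclodehydration of a C3 amine onto a C9a ketone. Quaternary C1 leaves C9 as the only site of proton loss.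
3. Ring D: an Ireland–Claisen shift from C9a–O makes C12–C13. β-Epoxidation of the C9a=C1 alkene and anti opening at C1 by the C14 ester then makes C1–O. C13 is set by conjugate reduction of the α-methylene lactone.
4. C1–C2: Negishi coupling of the ring C alkenyl iodide with an alkylzinc iodide that carries C3–NHBoc and finished ring E. This fragment comes from N-Boc-D-serinal acetonide, with C18 set by Felkin–Anh addition and C20 by hydrogenation.
5. Ring C: 4,4-dimethoxycyclohexa-2,5-dienone is desymmetrised by copper-catalysed ethyl addition (C10) and allylation (C9). The C9a and C11 carbinols come from reductions. Rings form in the order E, C, D, B, A.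

Key step: step 20

Labels: C1 (quaternary C–O), C2 (CH2), C3 (NCH), N4, C5–C8, C9, C9a, C10 (CHEt), C11 (CHOH), C12, C13 (CHMe), C14 (ring D C=O), C15 (13-methyl), C18 (ring E OCH), C20 (ring E CHMe). β is the face of ring C that carries the C10 ethyl group and α is the opposite face.

Assumption: the copper/phosphoramidite catalyst attacks the dienone ketal with the same facial sense as cyclohex-2-enone, so the (R,S,S)-ligand is specified. If the sense were opposite, the antipodal ligand would be used.

**Route**

Step 1
Reactants: 1 N-Boc-D-serinal acetonide; 2 ethyl 2-(bromomethyl)prop-2-enoate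
Product: 4 α-methylene lactone on the (4R)-oxazolidine (C18 S), via hydroxy ester 3 (not isolated)
Conditions: Zn dust, THF–sat aq NH4Cl, 0 °C to rt; then PPTS (cat), toluene, 60 °C
Reagents that add atoms: none
Why: Zinc Barbier 2-(alkoxycarbonyl)allylation of an aldehyde followed by acid-catalysed lactonisation is the standard entry to α-methylene-γ-butyrolactones, and the bulky N-Boc oxazolidine should impose Felkin–Anh attack so that C18 is formed anti to the C3 nitrogen, any syn epimer being removed by chromatography.

Step 2
Reactants: 4 α-methylene lactone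
Product: 5 cis-(2S,4S)-4-methyl lactone on the (4R)-oxazolidine
Conditions: H2 (1 atm), Pd/C, EtOAc, rt
Reagents that add atoms: none
Why: Heterogeneous catalytic hydrogenation should add hydrogen to the lactone face opposite the bulky C18 substituent and so place the C20 methyl group cis to it, and prior alkene migration into the ring would be reduced from the same face to the same product.

Step 3
Reactants: 5 cis-methyl lactone oxazolidine
Product: 6 N-Boc amino alcohol carrying ring E
Conditions: AcOH–H2O (4:1), 45 °C
Reagents that add atoms: none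
Why: Acid hydrolysis of the N,O-acetonide is faster than Boc cleavage under these mild aqueous conditions, no stereocentre is touched, and the freed primary alcohol cannot translactonise because that would need a seven-membered ring.

Step 4
Reactants: 6 N-Boc amino alcohol
Product: 7 N-Boc β-iodoamine carrying ring E
Conditions: I2, PPh3, imidazole, CH2Cl2, 0 °C to rt
Reagents that add atoms: iodine, SMILES II
Why: Appel-type iodination (alkoxyphosphonium formation, then SN2 by iodide at the primary carbon) is the usual route to N-Boc β-iodoamines and leaves C3, C18 and C20 untouched.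

Step 5
Reactants: 8 4,4-dimethoxycyclohexa-2,5-dien-1-one; 9 diethylzinc; 10 allyl acetate
Product: 12 (5S,6S)-6-allyl-5-ethyl-4,4-dimethoxycyclohex-2-en-1-one (ethyl β and allyl α), via zinc enolate 11 (not isolated)
Conditions: Cu(OTf)2 (2 mol %), (R,S,S)-binaphthol bis(1-phenylethyl)amine phosphoramidite (4 mol %), toluene, −25 °C; then 10, Pd(PPh3)4 (4 mol %), 0 °C; aq NH4Cl
Reagents that add atoms: none
Why: Copper-catalysed enantioselective conjugate addition of a dialkylzinc desymmetrises the prochiral dienone and sets C10 under ligand control, and the zinc enolate is then allylated at C9 by a Tsuji–Trost reaction anti to the new ethyl group.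

Step 6
Reactants: 12 allyl ethyl enone ketal
Product: 13 (5S,6S)-6-allyl-5-ethyl-2-iodo-4,4-dimethoxycyclohex-2-en-1-one
Conditions: I2, pyridine–CH2Cl2 (1:1), 0 °C to rt
Reagents that add atoms: iodine, SMILES II
Why: Pyridine-promoted α-iodination of an enone (conjugate addition of the amine, iodination of the enolate, elimination) is established for 4,4-disubstituted cyclohexenones and spares the ketal and the isolated terminal alkene.

Step 7
Reactants: 13 α-iodoenone
Product: 14 (1S,5S,6S)-6-allyl-5-ethyl-2-iodo-4,4-dimethoxycyclohex-2-en-1-ol (C9a–OH α)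
Conditions: (R)-2-methyl-CBS-oxazaborolidine (20 mol %), catecholborane, toluene, −78 °C; then MeOH, aq NaHCO3
Reagents that add atoms: none
Why: Corey–Bakshi–Shibata reduction in which the iodoalkene arm plays the large group, so that the (R)-catalyst should deliver hydride to the β face and give the α carbinol cis to the allyl group against the modest substrate preference, while catecholborane at −78 °C does not hydroborate the alkene.

Step 8
Reactants: 14 α allylic alcohol; 15 acryloyl chloride
Product: 16 C9a acrylate ester of 14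
Conditions: Et3N, DMAP (cat), CH2Cl2, −20 to 0 °C
Reagents that add atoms: none
Why: Base-mediated O-acylation of a secondary allylic alcohol proceeds with retention at C9a and brings in the three carbons C14, C13 and C15 of ring D.

Step 9
Reactants: 16 acrylate ketal
Product: 17 (1S,5S,6S)-6-allyl-5-ethyl-2-iodo-4-oxocyclohex-2-en-1-yl acrylate
Conditions: PPTS (cat), acetone–H2O (10:1), rt
Reagents that add atoms: water, SMILES O
Why: Acid-catalysed hydrolysis of the allylic ketal, which ionises easily, unmasks the C11 ketone without harming the ester, and C10 keeps its favoured equatorial position trans to the allyl group even though it is now enolisable.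

Step 10
Reactants: 17 β-iodoenone acrylate
Product: 18 (1S,4R,5S,6S)-6-allyl-5-ethyl-4-hydroxy-2-iodocyclohex-2-en-1-yl acrylate (C11–OH α)
Conditions: NaBH4, CeCl3·7H2O, MeOH, −78 °C
Reagents that add atoms: none
Why: Luche 1,2-reduction with axial hydride delivery from the β face, the face remote from the pseudoaxial C9a acyloxy group, should give the pseudoequatorial α alcohol at C11 trans to the C10 ethyl group.

Step 11
Reactants: 18 C11 alcohol
Product: 20 C11 TBS ether C9a 3-(pyrrolidin-1-yl)propanoate, via silyl ether acrylate 19 (not isolated)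
Conditions: TBSCl, imidazole, DMF, rt; then pyrrolidine, rt
Reagents that add atoms: tert-butyldimethylsilyl chloride, SMILES CC(C)(C)[Si](C)(C)Cl; pyrrolidine, SMILES C1CCNC1
Why: Silylation protects C11–OH against later lactonisation onto C14, and aza-Michael addition of pyrrolidine in the same flask turns the acrylate into an enolisable β-aminopropanoate whose amine is too poor a leaving group to be expelled from the enolate.

Step 12
Reactants: 20 β-aminopropanoate
Product: 23 C12 α-linked 3-(pyrrolidin-1-yl)propanoic acid on the C9a=C1 iodoalkene (C13 epimers), via silyl ketene acetal 21 (not isolated), via trimethylsilyl ester 22 (not isolated)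
Conditions: LiN(i-Pr)2, THF, −78 °C; TMSCl, −78 °C to rt, then 55 °C; MeOH–H2O
Reagents that add atoms: none
Why: Ireland–Claisen rearrangement of the silyl ketene acetal moves the ester suprafacially from the pseudoaxial α C9a–O bond to the α face of C12, which sets C12 by chirality transfer and shifts the iodoalkene to C9a=C1, the C13 epimers being irrelevant because C13 becomes sp2 in the next step.

Step 13
Reactants: 23 amino acid
Product: 25 methyl 2-(ring C C12-yl)acrylate alkenyl iodide, via ammonium iodide 24 (not isolated)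
Conditions: MeI, K2CO3, DMF, rt
Reagents that add atoms: iodomethane, SMILES CI
Why: Exhaustive methylation (carboxylate to methyl ester, amine to ammonium salt) and carbonate-induced E1cB elimination of N-methylpyrrolidine is the known way to unmask an α-substituted acrylate from a β-aminopropanoate Claisen product.

Step 14
Reactants: 25 alkenyl iodide; 7 N-Boc β-iodoamine
Product: 27 coupled triene ester with the C2–C3(NHBoc)–ring E chain on C1, via alkylzinc iodide 26 (not isolated)
Conditions: 7, Zn dust (I2-activated), DMF, rt; then 25, Pd2(dba)3 (2.5 mol %), SPhos (10 mol %), rt to 40 °C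
Reagents that add atoms: none
Why: Negishi coupling of a β-(Boc-amino)alkylzinc iodide made by direct zinc insertion in DMF, a reagent class known to couple with aryl and alkenyl iodides without loss of configuration, forms C1–C2, and the electron-rich biarylphosphine should make transmetalation and reductive elimination faster than β-elimination of the carbamate.

Step 15
Reactants: 27 triene ester
Product: 29 α-methylene lactone D with C1–O α and C9a–OH β, via β-epoxide 28 (not isolated)
Conditions: mCPBA (1.1 equiv), CH2Cl2, 0 °C; then CSA (10 mol %), H2O (2 equiv), rt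
Reagents that add atoms: 3-chloroperoxybenzoic acid, SMILES OOC(=O)c1cccc(Cl)c1; water, SMILES O
Why: Prilezhaev epoxidation selects the only electron-rich trisubstituted alkene and its β face, since the pseudoaxial C12 side chain and the C9 allyl group shield the α face, and acid then induces 5-exo anti opening at tertiary C1 by the C14 ester carbonyl with loss of methanol, so that C1–O is fixed α and ring D is cis-fused.

Step 16
Reactants: 29 α-methylene lactone
Product: 30 (13R)-methyl lactone D alcohol
Conditions: Cu(OAc)2·H2O (5 mol %), 1,2-(Ph2P)2C6H4 (5 mol %), (EtO)2MeSiH, t-BuOH, toluene, 0 °C; aq NH4Cl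
Reagents that add atoms: none
Why: Copper hydride conjugate reduction is selective for the α-methylene lactone over the isolated alkene, and protonation of the copper enolate by bulky tert-butanol on the convex face of ring D (the face of H12) should turn the new C13 methyl group to the concave face as the target requires.

Step 17
Reactants: 30 C9a alcohol
Product: 31 2-allyl ring C/D keto lactone with the NHBoc side chain
Conditions: Dess–Martin periodinane, CH2Cl2, 0 °C to rt
Reagents that add atoms: none
Why: Dess–Martin oxidation converts the hindered C9a alcohol into the ketone under nearly neutral conditions that should not epimerise C13 or C20.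

Step 18
Reactants: 31 keto lactone carbamate
Product: 33 ring B/C/D/E 1-pyrroline (C9a=N4), via ammonium trifluoroacetate 32 (not isolated)
Conditions: TFA–CH2Cl2 (1:4), 0 °C; then aq NaHCO3; 4 Å MS, CH2Cl2, rt
Reagents that add atoms: none
Why: Acidolysis of the carbamate and, after neutralisation, 5-exo-trig condensation of the C3 amine with the activated α-acyloxy ketone closes ring B as the 1-pyrroline, a process expected to outrun six-membered acyl transfer from either lactone.

Step 19
Reactants: 33 1-pyrroline; 15 acryloyl chloride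
Product: 34 N4-acryloyl C9-allyl enamide of the ring B/C/D/E core (TBS ether)
Conditions: i-Pr2NEt, BHT (trace), CH2Cl2, −40 to 0 °C
Reagents that add atoms: none
Why: Acylation of a ketimine with an acid chloride and base (classical enamide synthesis) passes through an N-acyliminium ion that can lose a proton only from C9 because C1 is quaternary, and low temperature with excess base should hold back aza-annulation through C9.

Step 20
Reactants: 34 N-acryloyl C-allyl enamide
Product: 35 pentacyclic α,β-unsaturated ene-lactam (TBS ether)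
Conditions: second-generation Grubbs catalyst RuCl2(=CHPh)(PCy3)(H2IMes) (10 mol %), 1,4-benzoquinone (20 mol %), CH2Cl2 (2 mM), 40 °C
Reagents that add atoms: none
Why: The ruthenium benzylidene should first exchange with the unhindered, electron-neutral C9 allyl terminus, and the resulting alkylidene then undergoes intramolecular [2+2] cycloaddition with the electron-poor acrylamide alkene and cycloreversion, which forms C6=C7 and expels ethene (Chauvin mechanism). The closest known reaction type is ring-closing metathesis of N-acryloyl amides and enamides that bear a second terminal alkene, giving six- and seven-membered α,β-unsaturated lactams. Ring A closes as a seven-membered ring (N4, C5, C6, C7, C8, C9, C9a) in which the new alkene is endocyclic and can only be Z. No stereocentre is created and none sits on a reacting carbon, so C1, C3, C10 to C13, C18 and C20 pass through unchanged. Only chemoselectivity is needed: the two monosubstituted alkenes must react while the tetrasubstituted C9=C9a enamide alkene stays inert on steric grounds, and acylation keeps N4 non-basic so that it does not bind ruthenium. The planar enamide holds both arms on the same edge of rings B and C, high dilution disfavours dimerisation, benzoquinone suppresses allyl-to-propenyl isomerisation by ruthenium hydrides, and 40 °C is not exceeded so that a 3-aza-Cope shift of the N-acryloyl enamide does not compete.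

Step 21
Reactants: 35 unsaturated ene-lactam
Product: 36 saturated ring A ene-lactam (TBS ether)
Conditions: H2 (1 atm), RhCl(PPh3)3 (10 mol %), toluene–EtOH (1:1), rt
Reagents that add atoms: none
Why: Homogeneous hydrogenation with the rhodium catalyst saturates the accessible cis-disubstituted C6=C7 alkene, leaves the tetrasubstituted C9=C9a enamide alkene alone and avoids hydrogenolysis of the allylic C1–O bond.

Step 22
Reactants: 36 ene-lactam
Product: 37 pentacyclic enamine TBS ether
Conditions: Zn(OAc)2 (10 mol %), (EtO)3SiH (3 equiv), THF, 40 °C; aq NaHCO3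
Reagents that add atoms: none
Why: Zinc-catalysed hydrosilylation of tertiary amides reduces the C5 lactam through the O-silyl hemiaminal and the iminium ion to the amine and is known to tolerate esters, so both lactones and the silyl ether should survive.

Step 23
Reactants: 37 enamine TBS ether
Product: 38 CNP0154902.3 (target)
Conditions: TBAF, AcOH (1:1), THF, rt
Reagents that add atoms: none
Why: Fluoride-mediated desilylation buffered with acetic acid frees C11–OH without a persistent alkoxide, which should prevent base-induced migration of the ring D acyl group from O1 to O11 and epimerisation at C13.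

**Compound list**
1 | tert-butyl (4R)-4-formyl-2,2-dimethyl-1,3-oxazolidine-3-carboxylate (N-Boc-D-serinal acetonide) | CC1(C)OC[C@H](C=O)N1C(=O)OC(C)(C)C | starting material
2 | ethyl 2-(bromomethyl)prop-2-enoate | CCOC(=O)C(=C)CBr | starting material
3 | ethyl 2-{(2S)-2-hydroxy-2-[(4R)-3-Boc-2,2-dimethyl-1,3-oxazolidin-4-yl]ethyl}prop-2-enoate (anti adduct) | CCOC(=O)C(=C)C[C@H](O)[C@H]1COC(C)(C)N1C(=O)OC(C)(C)C | intermediate
4 | tert-butyl (4R)-2,2-dimethyl-4-[(2S)-4-methylidene-5-oxooxolan-2-yl]-1,3-oxazolidine-3-carboxylate | CC1(C)OC[C@H]([C@@H]2CC(=C)C(=O)O2)N1C(=O)OC(C)(C)C | intermediate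
5 | tert-butyl (4R)-2,2-dimethyl-4-[(2S,4S)-4-methyl-5-oxooxolan-2-yl]-1,3-oxazolidine-3-carboxylate | CC1(C)OC[C@H]([C@@H]2C[C@H](C)C(=O)O2)N1C(=O)OC(C)(C)C | intermediate
6 | tert-butyl {(1R)-2-hydroxy-1-[(2S,4S)-4-methyl-5-oxooxolan-2-yl]ethyl}carbamate | OC[C@@H](NC(=O)OC(C)(C)C)[C@@H]1C[C@H](C)C(=O)O1 | intermediate
7 | tert-butyl {(1S)-2-iodo-1-[(2S,4S)-4-methyl-5-oxooxolan-2-yl]ethyl}carbamate | IC[C@@H](NC(=O)OC(C)(C)C)[C@@H]1C[C@H](C)C(=O)O1 | intermediate
8 | 4,4-dimethoxycyclohexa-2,5-dien-1-one | COC1(OC)C=CC(=O)C=C1 | starting material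
9 | diethylzinc | CC[Zn]CC | starting material
10 | allyl acetate | C=CCOC(C)=O | starting material
11 | ethylzinc dienolate of (5S)-5-ethyl-4,4-dimethoxycyclohex-2-enone | CC[C@H]1C=C(O[Zn]CC)C=CC1(OC)OC | intermediate
12 | (5S,6S)-6-allyl-5-ethyl-4,4-dimethoxycyclohex-2-en-1-one | CC[C@H]1[C@H](CC=C)C(=O)C=CC1(OC)OC | intermediate
13 | (5S,6S)-6-allyl-5-ethyl-2-iodo-4,4-dimethoxycyclohex-2-en-1-one | CC[C@H]1[C@H](CC=C)C(=O)C(I)=CC1(OC)OC | intermediate
14 | (1S,5S,6S)-6-allyl-5-ethyl-2-iodo-4,4-dimethoxycyclohex-2-en-1-ol | CC[C@H]1[C@H](CC=C)[C@H](O)C(I)=CC1(OC)OC | intermediate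
15 | acryloyl chloride | C=CC(=O)Cl | starting material
16 | (1S,5S,6S)-6-allyl-5-ethyl-2-iodo-4,4-dimethoxycyclohex-2-en-1-yl acrylate | CC[C@H]1[C@H](CC=C)[C@H](OC(=O)C=C)C(I)=CC1(OC)OC | intermediate
17 | (1S,5S,6S)-6-allyl-5-ethyl-2-iodo-4-oxocyclohex-2-en-1-yl acrylate | CC[C@H]1[C@H](CC=C)[C@H](OC(=O)C=C)C(I)=CC1=O | intermediate
18 | (1S,4R,5S,6S)-6-allyl-5-ethyl-4-hydroxy-2-iodocyclohex-2-en-1-yl acrylate | CC[C@H]1[C@H](CC=C)[C@H](OC(=O)C=C)C(I)=C[C@@H]1O | intermediate
19 | C11 TBS ether of 18 | CC[C@H]1[C@H](CC=C)[C@H](OC(=O)C=C)C(I)=C[C@@H]1O[Si](C)(C)C(C)(C)C | intermediate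
20 | C11 TBS ether, C9a 3-(pyrrolidin-1-yl)propanoate | CC[C@H]1[C@H](CC=C)[C@H](OC(=O)CCN2CCCC2)C(I)=C[C@@H]1O[Si](C)(C)C(C)(C)C | intermediate
21 | trimethylsilyl ketene acetal of 20 (alkene geometry of no consequence) | CC[C@H]1[C@H](CC=C)[C@H](OC(O[Si](C)(C)C)=CCN2CCCC2)C(I)=C[C@@H]1O[Si](C)(C)C(C)(C)C | intermediate
22 | trimethylsilyl ester of the rearranged acid (C12 chain α, C13 epimers) | CC[C@H]1[C@H](CC=C)C=C(I)[C@H](C(CN2CCCC2)C(=O)O[Si](C)(C)C)[C@@H]1O[Si](C)(C)C(C)(C)C | intermediate
23 | 2-(ring C C12-yl)-3-(pyrrolidin-1-yl)propanoic acid, C9a=C1 iodoalkene (C12 chain α, C13 epimers) | CC[C@H]1[C@H](CC=C)C=C(I)[C@H](C(CN2CCCC2)C(=O)O)[C@@H]1O[Si](C)(C)C(C)(C)C | intermediate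
24 | N-methylpyrrolidinium iodide methyl ester derived from 23 | CC[C@H]1[C@H](CC=C)C=C(I)[C@H](C(C[N+]2(C)CCCC2)C(=O)OC)[C@@H]1O[Si](C)(C)C(C)(C)C.[I-] | intermediate
25 | methyl 2-(ring C C12-yl)acrylate, C1 alkenyl iodide (allyl α, ethyl β, OTBS α, C12 chain α) | CC[C@H]1[C@H](CC=C)C=C(I)[C@H](C(=C)C(=O)OC)[C@@H]1O[Si](C)(C)C(C)(C)C | intermediate
26 | alkylzinc iodide from 7 | I[Zn]C[C@@H](NC(=O)OC(C)(C)C)[C@@H]1C[C@H](C)C(=O)O1 | intermediate
27 | coupled triene ester (C1 bears CH2–CH(NHBoc)–ring E) | CC[C@H]1[C@H](CC=C)C=C(C[C@@H](NC(=O)OC(C)(C)C)[C@@H]2C[C@H](C)C(=O)O2)[C@H](C(=C)C(=O)OC)[C@@H]1O[Si](C)(C)C(C)(C)C | intermediate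
28 | C9a/C1 β-epoxide of 27 | CC[C@H]1[C@H](CC=C)[C@H]2O[C@@]2(C[C@@H](NC(=O)OC(C)(C)C)[C@@H]3C[C@H](C)C(=O)O3)[C@H](C(=C)C(=O)OC)[C@@H]1O[Si](C)(C)C(C)(C)C | intermediate
29 | cis-fused α-methylene lactone D, C9a–OH β | CC[C@H]1[C@H](CC=C)[C@@H](O)[C@]2(C[C@@H](NC(=O)OC(C)(C)C)[C@@H]3C[C@H](C)C(=O)O3)OC(=O)C(=C)[C@@H]2[C@@H]1O[Si](C)(C)C(C)(C)C | intermediate
30 | (13R)-methyl lactone D, C9a–OH β | CC[C@H]1[C@H](CC=C)[C@@H](O)[C@]2(C[C@@H](NC(=O)OC(C)(C)C)[C@@H]3C[C@H](C)C(=O)O3)OC(=O)[C@H](C)[C@@H]2[C@@H]1O[Si](C)(C)C(C)(C)C | intermediate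
31 | 2-allyl ring C/D keto lactone with NHBoc/ring E side chain | CC[C@H]1[C@H](CC=C)C(=O)[C@]2(C[C@@H](NC(=O)OC(C)(C)C)[C@@H]3C[C@H](C)C(=O)O3)OC(=O)[C@H](C)[C@@H]2[C@@H]1O[Si](C)(C)C(C)(C)C | intermediate
32 | C3 ammonium trifluoroacetate of the keto lactone | CC[C@H]1[C@H](CC=C)C(=O)[C@]2(C[C@@H]([NH3+])[C@@H]3C[C@H](C)C(=O)O3)OC(=O)[C@H](C)[C@@H]2[C@@H]1O[Si](C)(C)C(C)(C)C.[O-]C(=O)C(F)(F)F | intermediate
33 | ring B/C/D/E 1-pyrroline (C9a=N4) | CC[C@H]1[C@H](CC=C)C2=N[C@@H]([C@@H]3C[C@H](C)C(=O)O3)C[C@]24OC(=O)[C@H](C)[C@@H]4[C@@H]1O[Si](C)(C)C(C)(C)C | intermediate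
34 | N4-acryloyl C9-allyl enamide (metathesis precursor) | CC[C@H]1C(CC=C)=C2N(C(=O)C=C)[C@@H]([C@@H]3C[C@H](C)C(=O)O3)C[C@]24OC(=O)[C@H](C)[C@@H]4[C@@H]1O[Si](C)(C)C(C)(C)C | intermediate
35 | pentacyclic α,β-unsaturated ene-lactam (metathesis product) | CC[C@H]1C2=C3N(C(=O)C=CC2)[C@@H]([C@@H]2C[C@H](C)C(=O)O2)C[C@]32OC(=O)[C@H](C)[C@@H]2[C@@H]1O[Si](C)(C)C(C)(C)C | intermediate
36 | pentacyclic saturated ring A ene-lactam | CC[C@H]1C2=C3N(C(=O)CCC2)[C@@H]([C@@H]2C[C@H](C)C(=O)O2)C[C@]32OC(=O)[C@H](C)[C@@H]2[C@@H]1O[Si](C)(C)C(C)(C)C | intermediate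
37 | pentacyclic enamine, C11 TBS ether | CC[C@H]1C2=C3N(CCCC2)[C@@H]([C@@H]2C[C@H](C)C(=O)O2)C[C@]32OC(=O)[C@H](C)[C@@H]2[C@@H]1O[Si](C)(C)C(C)(C)C | intermediate
38 | CNP0154902.3 (1R,3R,10S,11R,12R,13R,18S,20S) | CC[C@H]1C2=C3N(CCCC2)[C@@H]([C@@H]2C[C@H](C)C(=O)O2)C[C@]32OC(=O)[C@H](C)[C@@H]2[C@@H]1O | target

**Step count and risks**

Total step count: 23. Longest linear sequence: 19 steps (steps 5 to 23). Steps 1 to 4 supply iodide 7 for the coupling in step 14.

Steps most likely to fail:

Step 14. β-Elimination of the carbamate from the alkylzinc iodide, together with slow oxidative addition and transmetalation at the hindered C1 iodide, may consume the side-chain fragment by protodezincation before coupling occurs.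
- The fallback sets out from iodide 7 and replaces zinc by boron, which does not β-eliminate.
- Copper-catalysed borylation (B2pin2, CuI, PPh3, LiOMe, DMF, rt) would give the pinacol boronate F1.
- KHF2 in aqueous MeOH would convert it into the potassium trifluoroborate F2.
- Suzuki–Miyaura coupling of F2 with alkenyl iodide 25 (PdCl2(dppf), Cs2CO3, toluene–H2O, 80 °C, mildly acidic work-up to reclose any opened lactone) would come back to the route at 27.

Step 20. Several processes may stall ring closure: an unfavourable amide rotamer, chelation of the ruthenium alkylidene by the acrylamide carbonyl, alkene isomerisation, dimerisation, and thermal rearrangement of the N-acryloyl enamide.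
- The fallback sets out from keto lactone 31 and builds the C5–C8 chain on carbon first, closing ring A at N4–C5.
- Cross-metathesis with tert-butyl acrylate (second-generation Hoveyda–Grubbs catalyst RuCl2(=CH-C6H4-2-O-i-Pr)(H2IMes), CH2Cl2, 40 °C) would give the (E)-enoate F3.
- Hydrogenation (H2, Pd/C, EtOAc) would give the saturated tert-butyl ester F4.
- TFA followed by neutralisation would remove both acid-labile groups and close ring B to the imino acid F5.
- Activation with 2-chloro-1-methylpyridinium iodide and Et3N at high dilution would acylate N4 intramolecularly with loss of H9, coming back to the route at 36.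

Step 22. The enamide carbonyl is weakly Lewis basic. Hydrosilylation may therefore be sluggish, may stop at the hemiaminal stage, or may lose its preference for the lactam over the two lactones.
- The fallback sets out from lactam 36.
- Thionation with Lawesson's reagent (toluene, 80 °C), which prefers amides to esters, would give the thiolactam F6.
- Reductive desulfurisation with Raney Ni (THF–EtOH, rt) would come back to the route at 37.

**Further compounds**
F1 | step 14 | pinacol boronate of the side chain (B in place of I in 7) | CC1(C)OB(C[C@@H](NC(=O)OC(C)(C)C)[C@@H]2C[C@H](C)C(=O)O2)OC1(C)C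
F2 | step 14 | potassium trifluoroborate of the side chain | [K+].F[B-](F)(F)C[C@@H](NC(=O)OC(C)(C)C)[C@@H]1C[C@H](C)C(=O)O1
F3 | step 20 | (E)-tert-butyl 4-(C9-yl)but-2-enoate of keto lactone 31 | CC[C@H]1[C@H](C/C=C/C(=O)OC(C)(C)C)C(=O)[C@]2(C[C@@H](NC(=O)OC(C)(C)C)[C@@H]3C[C@H](C)C(=O)O3)OC(=O)[C@H](C)[C@@H]2[C@@H]1O[Si](C)(C)C(C)(C)C
F4 | step 20 | tert-butyl 4-(C9-yl)butanoate of the keto lactone | CC[C@H]1[C@H](CCCC(=O)OC(C)(C)C)C(=O)[C@]2(C[C@@H](NC(=O)OC(C)(C)C)[C@@H]3C[C@H](C)C(=O)O3)OC(=O)[C@H](C)[C@@H]2[C@@H]1O[Si](C)(C)C(C)(C)C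
F5 | step 20 | 1-pyrroline with a C9 butanoic acid chain (imino acid) | CC[C@H]1[C@H](CCCC(=O)O)C2=N[C@@H]([C@@H]3C[C@H](C)C(=O)O3)C[C@]24OC(=O)[C@H](C)[C@@H]4[C@@H]1O[Si](C)(C)C(C)(C)C
F6 | step 22 | C5 thiolactam of 36 | CC[C@H]1C2=C3N(C(=S)CCC2)[C@@H]([C@@H]2C[C@H](C)C(=O)O2)C[C@]32OC(=O)[C@H](C)[C@@H]2[C@@H]1O[Si](C)(C)C(C)(C)C
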